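**Retrosynthetic overview**

1. Numbering (cedrane): ring A = C1–C5 (C2 carries the CHO carbon C12); ring B = C1, C5, C6, C7, C11 (C6 carries CH3 and CH2OH, C13); ring C = C1, C11, C7, C8 (CO2H), C9, C10 (O-acyl).
2. Endgame disconnections: C10 ester (Yamaguchi, acid 30); C8–CO2H from a vinyl triflate (Pd/CO/H2O); C2–CHO and C10–OH from a γ-lactone C12(=O)–O–C10 (lactol, then dithiane).
3. Ring A is made last: C5–H by OH-directed hydrogenation of C4=C5; C2–C3 and C4=C5 are formed in one operation by a vinylphosphonium Michael addition/intramolecular Wittig annulation of keto-lactone 17.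
4. Enabling feature: on the quaternary bridgehead C1, the acidic lactone α-carbon C2 (held by the lactone fused to ring C at C1–C10) and the non-enolisable ring-B ketone C5 stand 1,3 to each other, so a two-carbon unit can bridge them; the lactone also fixes C2 and is later unmasked as CHO and the C10 hydroxyl.
5. Ring order: ring C (Birch alkylation, oxidation, enzymatic desymmetrisation; sets C1), ring B (Dieckmann, sets C7; C6 by methylation then exo hydroxymethylation), lactone (oxa-Michael, sets C10), ring A (key step, sets C2), then C5.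

Key step: step 12

Remark on the chemistry: the SMILES is read literally as (1R,2S,5S,6S,7S,10S), i.e. H-5 and the C6 CH2OH are both exo on the C5–C6 bridge, C4 is endo and rings A/B are trans-fused (strained); the route is built to deliver exactly this arrangement.

**Route**

Step 1
Reactants: 1 methyl benzoate; 2 allyl bromide
Product: 3 methyl 1-allylcyclohexa-2,5-diene-1-carboxylate
Conditions: K, NH3(l)/THF, t-BuOH (1 equiv), −78 °C; then 2, −78 °C → rt
Reagents that add atoms: none
Why: Birch reduction of the benzoate gives the ester dienolate, which is C-alkylated at the carboxyl-bearing carbon (Birch reductive alkylation); the product is achiral.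

Step 2
Reactants: 3 methyl 1-allylcyclohexa-2,5-diene-1-carboxylate
Product: 4 methyl 1-allyl-4-oxocyclohexa-2,5-diene-1-carboxylate
Conditions: CrO3 (cat.), t-BuOOH (70 % aq.), CH2Cl2, rt
Reagents that add atoms: tert-butyl hydroperoxide, CC(C)(C)OO
Why: Chromium-catalysed allylic oxidation with t-BuOOH should attack the doubly allylic ring CH2 in preference to the side-chain allylic CH2 and give the prochiral cross-conjugated dienone.

Step 3
Reactants: 4 methyl 1-allyl-4-oxocyclohexa-2,5-diene-1-carboxylate
Product: 5 methyl (R)-1-allyl-4-oxocyclohex-2-ene-1-carboxylate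
Conditions: ene-reductase (Old Yellow Enzyme family, variant selected for the R enone), NADP+ (cat.), alcohol dehydrogenase, i-PrOH, phosphate buffer pH 7.5/DMSO, 30 °C
Reagents that add atoms: none
Why: Enzymatic conjugate reduction (ene-reductase desymmetrisation of a prochiral 4,4-disubstituted cyclohexadienone) saturates one of the two enantiotopic C=C bonds and thereby sets the quaternary centre C1.

Step 4
Reactants: 5 methyl (R)-1-allyl-4-oxocyclohex-2-ene-1-carboxylate; 6 tert-butyl bromoacetate
Product: 7 methyl 1-allyl-5-(2-tert-butoxy-2-oxoethyl)-4-oxocyclohex-2-ene-1-carboxylate (C1 as in 5, both C5 epimers)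
Conditions: LiN(i-Pr)2, THF, −78 °C; then 6, −78 → −20 °C
Reagents that add atoms: none
Why: Kinetic deprotonation of the enone occurs at the α′ CH2 (future C7) and the lithium enolate is alkylated by the α-bromo ester (enolate alkylation); C7 forms as an epimer mixture that is equilibrated in step 5.

Step 5
Reactants: 7 methyl 1-allyl-5-(2-tert-butoxy-2-oxoethyl)-4-oxocyclohex-2-ene-1-carboxylate
Product: 9 C6-methyl β-keto tert-butyl ester, via Dieckmann β-keto ester 8 (not isolated)
Conditions: KOt-Bu (2.2 equiv), t-BuOH/THF, 0 °C → rt; then MeI (3 equiv), rt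
Reagents that add atoms: iodomethane, CI
Why: Dieckmann condensation under reversible tert-butoxide/tert-butanol conditions: C7 epimerises through the ring-ketone enolate, only the epimer with the acetate arm cis to the C1 ester can bridge (this fixes C7), and the β-keto ester enolate is the thermodynamic sink, which is C-methylated in the same flask; the configuration at C6 is without consequence.

Step 6
Reactants: 9 C6-methyl β-keto tert-butyl ester
Product: 11 C6-methyl diketone, via β-keto acid 10 (not isolated)
Conditions: CF3CO2H, CH2Cl2, rt; then toluene, 90 °C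
Reagents that add atoms: none
Why: Acidolysis of the tert-butyl ester followed by thermal decarboxylation of the β-keto acid through the C5=C6 enol gives the methyl ketone; C6 is re-formed as a mixture that is erased by enolisation in step 7.

Step 7
Reactants: 11 C6-methyl diketone
Product: 12 C6-hydroxymethyl diketone (CH2OH exo, CH3 endo)
Conditions: LiN(i-Pr)2, THF, −78 °C; CH2O (gas), −78 °C; H2O
Reagents that add atoms: formaldehyde, C=O
Why: C6–H is the only enolisable position (C7 is a bridgehead, C1 is quaternary) and the aldol addition to formaldehyde is expected on the exo face of the C5–C6 bridge, away from the C8–C10 bridge, which puts CH2OH exo and CH3 endo at C6 as in the target.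

Step 8
Reactants: 12 C6-hydroxymethyl diketone
Product: 13 silyl ether diketone
Conditions: TBSCl, imidazole, DMF, rt
Reagents that add atoms: tert-butyldimethylsilyl chloride, CC(C)(C)[Si](C)(C)Cl
Why: Standard silylation of the primary alcohol, which also blocks retro-aldol loss of formaldehyde in the later base steps.

Step 9
Reactants: 13 silyl ether diketone
Product: 15 C12 carboxylic acid, via C12 aldehyde 14 (not isolated)
Conditions: O3, CH2Cl2/MeOH, −78 °C (Sudan red 7B as indicator); Me2S; then NaClO2, NaH2PO4, 2-methylbut-2-ene, t-BuOH/H2O, 0 °C → rt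
Reagents that add atoms: ozone, [O-][O+]=O; sodium chlorite, [Na+].[O-]Cl=O
Why: Ozone cleaves the isolated terminal alkene much faster than the electron-poor enone C=C (selective ozonolysis) and Pinnick oxidation converts the aldehyde into the acid without touching the ketones.

Step 10
Reactants: 15 C12 carboxylic acid
Product: 16 keto-lactone
Conditions: DBU (0.2 equiv), CH2Cl2, rt
Reagents that add atoms: none
Why: Base-catalysed intramolecular oxa-Michael addition (5-exo-trig) of the carboxylate to C10 of the enone gives the cis-fused γ-lactone; because the acid arm is tethered to C1 the oxygen can only enter on the face of ring C that carries C2, which sets C10.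

Step 11
Reactants: 16 keto-lactone
Product: 17 vinyl triflate keto-lactone
Conditions: Tf2O, 2,6-di-tert-butyl-4-methylpyridine, CH2Cl2, 0 °C → rt
Reagents that add atoms: trifluoromethanesulfonic anhydride, O=S(=O)(OS(=O)(=O)C(F)(F)F)C(F)(F)F
Why: O-Triflation of the C8 ketone and loss of a C9 proton (C7 is a bridgehead, so only one regioisomer is possible) gives the enol triflate without an enolate that could expel the β-acyloxy group; the C5 ketone has no α-hydrogen and is left alone.

Step 12
Reactants: 17 vinyl triflate keto-lactone; 18 vinyltriphenylphosphonium bromide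
Product: 20 ring-A cyclopentene lactone, via phosphonium ylide 19 (not isolated)
Conditions: LiN(SiMe3)2 (1.05 equiv), THF, −78 °C; 18, THF/DMF, −78 °C → rt; then 60 °C
Reagents that add atoms: none
Why: The lithium enolate of the γ-lactone (C2) adds to the vinylphosphonium salt (Michael addition, new C2–C3 bond) and the resulting ylide at C4 attacks the C5 ketone intramolecularly, collapse of the oxaphosphetane giving the C4=C5 alkene (Wittig olefination, new C4–C5 bond). The closest known reaction type is the vinylphosphonium cycloalkene annulation of keto enolates (Michael addition/intramolecular Wittig). Ring A closes in the Wittig step by 5-exo-trig attack of the ylide carbon on the ketone carbonyl from the exo face, the only face that the arm on bridgehead C1 can reach. The single new stereocentre C2 is controlled by the lactone: ring A can only be cis-fused to the five-membered lactone, so closure is possible only from the C2 epimer whose phosphonioethyl arm lies on the side of C5, and the other epimer equilibrates through the lactone enolate. The step needs site-selective deprotonation and C-alkylation, which the substrate secures because C2–H2 is the only acidic position (the C5 ketone has no α-hydrogen, C7 is a bridgehead) and the vinyl triflate is inert to the amide base and to the ylide.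

Step 13
Reactants: 20 ring-A cyclopentene lactone
Product: 21 cyclopentene lactone alcohol
Conditions: HF·pyridine, THF/pyridine, 0 °C → rt
Reagents that add atoms: none
Why: Fluoride cleaves the primary silyl ether (desilylation) and frees the C13 hydroxyl needed as the directing group; lactone and vinyl triflate are stable to buffered HF.

Step 14
Reactants: 21 cyclopentene lactone alcohol
Product: 22 saturated lactone alcohol (H-5 exo)
Conditions: [Ir(cod)(PCy3)(py)]PF6 (20 mol %), H2 (1 atm), CH2Cl2, rt
Reagents that add atoms: none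
Why: Hydroxyl-directed homogeneous hydrogenation: the cationic iridium catalyst is bound by the exo C13 hydroxyl and should deliver H2 to the exo face of C4=C5, so that H-5 is placed exo (syn to CH2OH) and C4 endo under kinetic control, although this trans A/B fusion is the strained one.

Step 15
Reactants: 22 saturated lactone alcohol
Product: 23 saturated lactone silyl ether
Conditions: TBSCl, imidazole, DMF, rt
Reagents that add atoms: tert-butyldimethylsilyl chloride, CC(C)(C)[Si](C)(C)Cl
Why: Silylation of the primary alcohol so that only the C10 hydroxyl is free for the later acylation.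

Step 16
Reactants: 23 saturated lactone silyl ether
Product: 24 lactol
Conditions: i-Bu2AlH (1.2 equiv), CH2Cl2, −78 °C; aqueous potassium sodium tartrate
Reagents that add atoms: none
Why: Partial reduction of the γ-lactone to the lactol with i-Bu2AlH at low temperature; the vinyl triflate and the silyl ether are inert under these conditions.

Step 17
Reactants: 24 lactol
Product: 25 dithiane alcohol
Conditions: HS(CH2)3SH, BF3·OEt2, CH2Cl2, −40 → −20 °C
Reagents that add atoms: propane-1,3-dithiol, SCCCS
Why: Lewis-acid-mediated thioacetalisation opens the lactol to the 1,3-dithiane (masked C12 aldehyde) and releases the C10 hydroxyl; C2 and C10 are not touched, and the allylic C10–O bond should not ionise because the alkene carries the triflate.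

Step 18
Reactants: 26 oct-7-yn-1-ol
Product: 27 tert-butyldimethyl(oct-7-yn-1-yloxy)silane
Conditions: TBSCl, imidazole, CH2Cl2, rt
Reagents that add atoms: tert-butyldimethylsilyl chloride, CC(C)(C)[Si](C)(C)Cl
Why: Standard silylation of the primary alcohol.

Step 19
Reactants: 27 tert-butyldimethyl(oct-7-yn-1-yloxy)silane; 28 8-bromooctanoic acid
Product: 29 16-(tert-butyldimethylsilyloxy)hexadec-9-ynoic acid
Conditions: 27 (2.1 equiv), n-BuLi (2.1 equiv), THF/DMPU, −78 → 0 °C; then 28 (1 equiv), 0 °C → rt; dilute HCl
Reagents that add atoms: none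
Why: The lithium acetylide first deprotonates the acid and then displaces the primary bromide of the lithium carboxylate (acetylide alkylation), joining the two halves of the C16 chain with the alkyne at the 9,10-position.

Step 20
Reactants: 29 16-(tert-butyldimethylsilyloxy)hexadec-9-ynoic acid
Product: 30 (9Z)-16-(tert-butyldimethylsilyloxy)hexadec-9-enoic acid
Conditions: H2 (1 atm), Pd/CaCO3 poisoned with Pb(OAc)2, quinoline, EtOAc, rt
Reagents that add atoms: none
Why: Semihydrogenation over lead-poisoned palladium adds H2 syn to the alkyne and gives the Z alkene (Lindlar reduction).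

Step 21
Reactants: 25 dithiane alcohol; 30 (9Z)-16-(tert-butyldimethylsilyloxy)hexadec-9-enoic acid
Product: 32 C10 ester, via mixed anhydride 31 (not isolated)
Conditions: 30, 2,4,6-trichlorobenzoyl chloride, Et3N, THF, rt; then 25, DMAP, toluene, rt → 40 °C
Reagents that add atoms: none
Why: Yamaguchi esterification through the mixed anhydride acylates the hindered secondary C10 alcohol with retention at C10, the dithiane and the vinyl triflate being inert to DMAP and triethylamine.

Step 22
Reactants: 32 C10 ester
Product: 33 C8 carboxylic acid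
Conditions: Pd(OAc)2 (10 mol %), 1,1′-bis(diphenylphosphino)ferrocene, CO (1 atm), KOAc, DMF/H2O, 50 °C
Reagents that add atoms: carbon monoxide, [C-]#[O+]; water, O
Why: Oxidative addition of zerovalent palladium into the vinyl triflate, CO insertion and hydrolysis of the acylpalladium species give the C8 carboxylic acid directly (hydroxycarbonylation), so that no protecting group is needed for this acid.

Step 23
Reactants: 33 C8 carboxylic acid
Product: 34 aldehyde bis-silyl ether
Conditions: PhI(O2CCF3)2, MeCN/H2O (9:1), 0 °C
Reagents that add atoms: water, O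
Why: Oxidative dethioacetalisation with the hypervalent iodine reagent releases the C12 aldehyde under mild, slightly acidic conditions that should not epimerise C2 or touch the Z alkene.

Step 24
Reactants: 34 aldehyde bis-silyl ether
Product: 35 target
Conditions: HF·pyridine, THF/pyridine, 0 °C → rt
Reagents that add atoms: none
Why: Fluoride-mediated cleavage of both primary silyl ethers under buffered conditions that should spare the aldehyde, the allylic ester, the acid and the alkenes.

**Compound list**

1 | methyl benzoate | COC(=O)c1ccccc1 | starting material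
2 | allyl bromide (3-bromoprop-1-ene) | C=CCBr | starting material
3 | methyl 1-allylcyclohexa-2,5-diene-1-carboxylate | C=CCC1(C(=O)OC)C=CCC=C1 | intermediate
4 | methyl 1-allyl-4-oxocyclohexa-2,5-diene-1-carboxylate | C=CCC1(C(=O)OC)C=CC(=O)C=C1 | intermediate
5 | methyl (R)-1-allyl-4-oxocyclohex-2-ene-1-carboxylate | O=C1C=C[C@@](CC=C)(C(=O)OC)CC1 | intermediate
6 | tert-butyl bromoacetate | CC(C)(C)OC(=O)CBr | starting material
7 | methyl 1-allyl-5-(2-tert-butoxy-2-oxoethyl)-4-oxocyclohex-2-ene-1-carboxylate, C1 as in 5, both C5 epimers | O=C1C=C[C@@](CC=C)(C(=O)OC)CC1CC(=O)OC(C)(C)C | intermediate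
8 | Dieckmann β-keto ester: bicyclo[3.2.1]octene (rings B and C) with C5 and C8 ketones, C9=C10, allyl on C1, H and CO2t-Bu on C6; C1 and C7 as in the target | CC(C)(C)OC(=O)C1[C@@H]2C[C@](C=CC2=O)(CC=C)C1=O | intermediate
9 | C6-methyl β-keto tert-butyl ester: as 8 with CH3 and CO2t-Bu on C6 (C6 configuration inconsequential) | CC(C)(C)OC(=O)C1(C)[C@@H]2C[C@](C=CC2=O)(CC=C)C1=O | intermediate
10 | β-keto acid: as 9 with CO2H on C6 | OC(=O)C1(C)[C@@H]2C[C@](C=CC2=O)(CC=C)C1=O | intermediate
11 | C6-methyl diketone: C5 and C8 ketones, C9=C10, allyl on C1, H and CH3 on C6 (C6 epimers) | CC1[C@@H]2C[C@](C=CC2=O)(CC=C)C1=O | intermediate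
12 | C6-hydroxymethyl diketone: as 11 with CH2OH exo and CH3 endo on C6 | C[C@@]1(CO)[C@@H]2C[C@](C=CC2=O)(CC=C)C1=O | intermediate
13 | silyl ether diketone: TBS ether of 12 | C[C@@]1(CO[Si](C)(C)C(C)(C)C)[C@@H]2C[C@](C=CC2=O)(CC=C)C1=O | intermediate
14 | C12 aldehyde: as 13 with CH2CHO (C2, C12) on C1 | C[C@@]1(CO[Si](C)(C)C(C)(C)C)[C@@H]2C[C@](C=CC2=O)(CC=O)C1=O | intermediate
15 | C12 carboxylic acid: as 13 with CH2CO2H on C1 | C[C@@]1(CO[Si](C)(C)C(C)(C)C)[C@@H]2C[C@](C=CC2=O)(CC(=O)O)C1=O | intermediate
16 | keto-lactone: γ-lactone C12(=O)–O–C10 cis-fused to ring C at C1–C10, ketones at C5 and C8, C9 CH2, C6 with CH3 endo and CH2OTBS exo | C[C@@]1(CO[Si](C)(C)C(C)(C)C)[C@@H]2C[C@]3(CC(=O)O[C@H]3CC2=O)C1=O | intermediate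
17 | vinyl triflate keto-lactone: as 16 with C8(OTf)=C9 | C[C@@]1(CO[Si](C)(C)C(C)(C)C)[C@@H]2C[C@]3(CC(=O)O[C@H]3C=C2OS(=O)(=O)C(F)(F)F)C1=O | intermediate
18 | vinyltriphenylphosphonium bromide | C=C[P+](c1ccccc1)(c1ccccc1)c1ccccc1.[Br-] | starting material
19 | phosphonium ylide: 17 carrying CH2–CH=PPh3 (C3, C4) on C2, arm on the side of C5 | C[C@@]1(CO[Si](C)(C)C(C)(C)C)[C@@H]2C[C@]3([C@H](CC=P(c4ccccc4)(c4ccccc4)c4ccccc4)C(=O)O[C@H]3C=C2OS(=O)(=O)C(F)(F)F)C1=O | intermediate
20 | ring-A cyclopentene lactone: tetracycle with C4=C5, lactone C12(=O)–O–C10 cis-fused to rings A and C, H-2 syn to C11, C8(OTf)=C9, C6 with CH3 endo and CH2OTBS exo | C[C@@]1(CO[Si](C)(C)C(C)(C)C)[C@@H]2C[C@]3([C@@H](OC4=O)C=C2OS(=O)(=O)C(F)(F)F)[C@@H]4CC=C13 | intermediate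
21 | cyclopentene lactone alcohol: 20 with free C13–OH | C[C@@]1(CO)[C@@H]2C[C@]3([C@@H](OC4=O)C=C2OS(=O)(=O)C(F)(F)F)[C@@H]4CC=C13 | intermediate
22 | saturated lactone alcohol: as 21 with C4H2 and C5–H exo (syn to CH2OH; rings A/B trans-fused) | C[C@@]1(CO)[C@@H]2C[C@]3([C@@H](OC4=O)C=C2OS(=O)(=O)C(F)(F)F)[C@@H]4CC[C@@H]13 | intermediate
23 | saturated lactone silyl ether: TBS ether of 22 | C[C@@]1(CO[Si](C)(C)C(C)(C)C)[C@@H]2C[C@]3([C@@H](OC4=O)C=C2OS(=O)(=O)C(F)(F)F)[C@@H]4CC[C@@H]13 | intermediate
24 | lactol: as 23 with C12 as CH(OH) (anomer mixture) | C[C@@]1(CO[Si](C)(C)C(C)(C)C)[C@@H]2C[C@]3([C@@H](OC4O)C=C2OS(=O)(=O)C(F)(F)F)[C@@H]4CC[C@@H]13 | intermediate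
25 | dithiane alcohol: C2 carries 1,3-dithian-2-yl (C12), C10–OH free, C8(OTf)=C9, C13–OTBS; all centres as in the target | C[C@@]1(CO[Si](C)(C)C(C)(C)C)[C@@H]2C[C@]3([C@@H](O)C=C2OS(=O)(=O)C(F)(F)F)[C@@H](C4SCCCS4)CC[C@@H]13 | intermediate
26 | oct-7-yn-1-ol | C#CCCCCCCO | starting material
27 | tert-butyldimethyl(oct-7-yn-1-yloxy)silane | C#CCCCCCCO[Si](C)(C)C(C)(C)C | intermediate
28 | 8-bromooctanoic acid | OC(=O)CCCCCCCBr | starting material
29 | 16-(tert-butyldimethylsilyloxy)hexadec-9-ynoic acid | OC(=O)CCCCCCCC#CCCCCCCO[Si](C)(C)C(C)(C)C | intermediate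
30 | (9Z)-16-(tert-butyldimethylsilyloxy)hexadec-9-enoic acid | OC(=O)CCCCCCC/C=C\CCCCCCO[Si](C)(C)C(C)(C)C | intermediate
31 | mixed anhydride of 30 with 2,4,6-trichlorobenzoic acid | O=C(OC(=O)c1c(Cl)cc(Cl)cc1Cl)CCCCCCC/C=C\CCCCCCO[Si](C)(C)C(C)(C)C | intermediate
32 | C10 ester: 25 acylated at O–C10 by 30 | C[C@@]1(CO[Si](C)(C)C(C)(C)C)[C@@H]2C[C@]3([C@@H](OC(=O)CCCCCCC/C=C\CCCCCCO[Si](C)(C)C(C)(C)C)C=C2OS(=O)(=O)C(F)(F)F)[C@@H](C4SCCCS4)CC[C@@H]13 | intermediate
33 | C8 carboxylic acid: as 32 with CO2H in place of OTf | C[C@@]1(CO[Si](C)(C)C(C)(C)C)[C@@H]2C[C@]3([C@@H](OC(=O)CCCCCCC/C=C\CCCCCCO[Si](C)(C)C(C)(C)C)C=C2C(=O)O)[C@@H](C4SCCCS4)CC[C@@H]13 | intermediate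
34 | aldehyde bis-silyl ether: as 33 with CHO on C2 | C[C@@]1(CO[Si](C)(C)C(C)(C)C)[C@@H]2C[C@]3([C@@H](OC(=O)CCCCCCC/C=C\CCCCCCO[Si](C)(C)C(C)(C)C)C=C2C(=O)O)[C@@H](C=O)CC[C@@H]13 | intermediate
35 | (1R,2S,5S,6S,7S,10S)-2-formyl-10-{[(9Z)-16-hydroxyhexadec-9-enoyl]oxy}-6-(hydroxymethyl)-6-methyltricyclo[5.3.1.0^{1,5}]undec-8-ene-8-carboxylic acid | C[C@@]1(CO)[C@@H]2C[C@]3([C@@H](OC(=O)CCCCCCC/C=C\CCCCCCO)C=C2C(=O)O)[C@@H](C=O)CC[C@@H]13 | target

**Step count and risks**

Total step count: 24. Longest linear sequence: 21 steps (steps 1–17 and 21–24).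

Steps most likely to fail:

1. Step 14. Hydrogen may be delivered to the endo face, or the double bond may migrate without being reduced, because exo delivery builds the strained trans A/B fusion; the lactone carbonyl may also compete as a directing group. The fallback replaces hydrogenation by hydroboration and deoxygenation; it sets out from 21 and comes back at 23. Borane (BH3·THF, 0 °C → rt) is added to 21; the C13 alkoxyborane should deliver B–H to the exo face, boron to C4 and hydrogen to C5, and oxidation with NaBO3·4H2O gives the C4,C13-diol F1. The primary alcohol is silylated (TBSCl, imidazole) to the C13 silyl ether F2. The C4 alcohol is converted with 1,1′-thiocarbonyldiimidazole and DMAP into the C4 imidazolylthiocarbonate F3, and Barton–McCombie reduction (Bu3SnH, AIBN, toluene, 80 °C) gives 23.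

2. Step 12. The intramolecular Wittig closure may fail at the doubly neopentyl C5 ketone, so that the ylide is only protonated or the lactone enolate is alkylated twice. The fallback forms the two bonds in separate operations; it sets out from 17 and comes back at 20. Compound 17 is deprotonated with LiN(SiMe3)2 and alkylated with allyl bromide 2 to give the C2-allyl keto-lactone F4 (C2 epimers equilibrated with DBU). Selective ozonolysis of the terminal alkene (O3, CH2Cl2, −78 °C; PPh3) gives the C4 aldehyde F5. Intramolecular McMurry coupling of the C4 aldehyde with the C5 ketone (TiCl3, zinc–copper couple, DME, reflux) gives 20.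

3. Step 3. The enzyme may not accept the substrate, may over-reduce it, or may give low enantioselectivity. The fallback replaces desymmetrisation by resolution; it sets out from 4 and comes back at 5. Conjugate reduction of 4 with K[(s-Bu)3BH] (THF, −78 °C) gives the racemic enone F6, which is resolved by preparative chromatography on a chiral stationary phase to give 5; the S enantiomer is set aside.

**Further compounds**

F1 | step 14 | C4,C13-diol: 21 with C4–OH and C5–H added syn on the exo face | C[C@@]1(CO)[C@@H]2C[C@]3([C@@H](OC4=O)C=C2OS(=O)(=O)C(F)(F)F)[C@@H]4C[C@H](O)[C@@H]13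
F2 | step 14 | C13 silyl ether of F1 | C[C@@]1(CO[Si](C)(C)C(C)(C)C)[C@@H]2C[C@]3([C@@H](OC4=O)C=C2OS(=O)(=O)C(F)(F)F)[C@@H]4C[C@H](O)[C@@H]13
F3 | step 14 | C4 imidazolylthiocarbonate of F2 | C[C@@]1(CO[Si](C)(C)C(C)(C)C)[C@@H]2C[C@]3([C@@H](OC4=O)C=C2OS(=O)(=O)C(F)(F)F)[C@@H]4C[C@H](OC(=S)n5ccnc5)[C@@H]13
F4 | step 12 | C2-allyl keto-lactone: 17 with allyl on C2, on the side of C5 | C[C@@]1(CO[Si](C)(C)C(C)(C)C)[C@@H]2C[C@]3([C@H](CC=C)C(=O)O[C@H]3C=C2OS(=O)(=O)C(F)(F)F)C1=O
F5 | step 12 | C4 aldehyde: 17 with CH2CHO (C3, C4) on C2 | C[C@@]1(CO[Si](C)(C)C(C)(C)C)[C@@H]2C[C@]3([C@H](CC=O)C(=O)O[C@H]3C=C2OS(=O)(=O)C(F)(F)F)C1=O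
F6 | step 3 | racemic methyl 1-allyl-4-oxocyclohex-2-ene-1-carboxylate | O=C1C=CC(CC=C)(C(=O)OC)CC1
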